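**Plan**

- Core numbering used below (6-oxabicyclo[3.2.1]octane): C1 quaternary carbon (Me, bonded to C7H2–O6), C2 carbinol, C3, C4, C5 quaternary carbon (Me, bonded to O6), C8 the one-carbon bridge that carries the side chain.
- Retrosynthesis: cut first the C(sp3)–C(sp2) bond between the CH2CH2 arm on C8 and the C(Me)=CH unit (B-alkyl Suzuki–Miyaura coupling). Then cut C2–C3 and C8–C5 together, which opens the bicycle to an acyclic aldehyde carrying an allylsilane and a 1-methylcyclopropyl ether.
- Enabling feature: C5 is a tertiary ether carbon 1,4 to the C2 carbinol and tied through the O6–C7 bridge to C1. A 1-methylcyclopropyl ether on O6 is a homo-enol ether whose CH2 can add to a C2 aldehyde, leaving C5 as a ring oxocarbenium ion within reach of an allylsilane on C1.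
- Forward order: quaternary C1, then the ether tether on O6, then the oxepane ring (C2–C3) followed by the cyclohexane and tetrahydrofuran rings (C8–C5) in one cascade, then the side chain with the coumarin.
- Stereochemistry: C1 from a Sharpless epoxidation relayed by a stereospecific 1,2-siloxymethyl shift; C2, C5 and C8 set in the cascade under control of C1; the (E)-alkene from an (E)-enol triflate coupled with retention.

Key step: step 11

**Route**

Step 1
Reactants: 1 (2E)-3-methylpent-2-en-4-yn-1-ol
Product: 2 (2E)-3-methylpenta-2,4-dien-1-ol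
Conditions: H2 (1 atm), Pd/CaCO3 poisoned with Pb(OAc)2, quinoline, EtOAc, 20 °C
Reagents that add atoms: none
Why: Lindlar-type semi-hydrogenation of the terminal alkyne should stop at the vinyl group and leave the trisubstituted (E)-allylic alcohol untouched.

Step 2
Reactants: 2 (2E)-3-methylpenta-2,4-dien-1-ol
Product: 3 [(2S,3S)-3-ethenyl-3-methyloxiran-2-yl]methanol
Conditions: Ti(OiPr)4 (10 mol %), L-(+)-diethyl tartrate (12 mol %), tBuOOH, 4 Å molecular sieves, CH2Cl2, −25 °C
Reagents that add atoms: tert-butyl hydroperoxide, CC(C)(C)OO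
Why: Sharpless asymmetric epoxidation is directed by the allylic hydroxyl to the 2,3-alkene only, and L-(+)-tartrate should deliver oxygen to the face that gives the (2S,3S)-epoxide, as with other (E)-3,3-disubstituted allylic alcohols.

Step 3
Reactants: 3 [(2S,3S)-3-ethenyl-3-methyloxiran-2-yl]methanol
Product: 4 tert-butyl{[(2S,3S)-3-ethenyl-3-methyloxiran-2-yl]methoxy}dimethylsilane
Conditions: TBSCl, imidazole, DMF, 0 °C
Reagents that add atoms: tert-butyldimethylsilyl chloride, CC(C)(C)[Si](C)(C)Cl
Why: Standard silylation of the primary alcohol under basic conditions that the acid-labile vinyl epoxide tolerates; the bulky silyl ether is the migrating-group precursor for step 4.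

Step 4
Reactants: 4 tert-butyl{[(2S,3S)-3-ethenyl-3-methyloxiran-2-yl]methoxy}dimethylsilane
Product: 6 (2R)-2-({[tert-butyl(dimethyl)silyl]oxy}methyl)-2-methylbut-3-en-1-ol, via aldehyde 5 (not isolated)
Conditions: MeAl(OAr)2 (Ar = 4-bromo-2,6-di-tert-butylphenyl, 2 equiv), CH2Cl2, −78 °C; then NaBH4, MeOH, −78 → 0 °C
Reagents that add atoms: none
Why: The bulky aluminium Lewis acid should open the epoxide at the tertiary allylic carbon while the siloxymethyl group shifts anti to the departing oxygen (organoaluminium-promoted epoxy silyl ether to β-siloxy aldehyde rearrangement, a semipinacol-type 1,2-shift), so the epoxide configuration is relayed to the quaternary carbon with inversion; borohydride then reduces the non-enolisable aldehyde 5 in the same flask under conditions too mild for the 1,3-silyl migration that would racemise 6.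

Step 5
Reactants: 6 (2R)-2-({[tert-butyl(dimethyl)silyl]oxy}methyl)-2-methylbut-3-en-1-ol
Product: 7 (2R)-2-({[tert-butyl(dimethyl)silyl]oxy}methyl)-2-methylbut-3-en-1-yl acetate
Conditions: Ac2O, pyridine, DMAP (cat.), CH2Cl2, 0 → 20 °C
Reagents that add atoms: acetic anhydride, CC(=O)OC(C)=O
Why: Base-catalysed acylation of the free primary alcohol differentiates the two CH2O arms for good and supplies the carbonyl carbon that becomes C5.

Step 6
Reactants: 7 (2R)-2-({[tert-butyl(dimethyl)silyl]oxy}methyl)-2-methylbut-3-en-1-yl acetate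
Product: 8 tert-butyl(dimethyl){[(2R)-2-methyl-2-{[(prop-1-en-2-yl)oxy]methyl}but-3-en-1-yl]oxy}silane
Conditions: Cp2Ti(μ-Cl)(μ-CH2)AlMe2, pyridine, THF/toluene, −40 → 0 °C
Reagents that add atoms: Tebbe reagent Cp2Ti(μ-Cl)(μ-CH2)AlMe2 (the μ-chloro bridge written as a formal Cl+/Al− pair), C[Al-]1(C)C[Ti](C2C=CC=C2)(C2C=CC=C2)[Cl+]1
Why: Tebbe methylenation should convert the acetate C=O into C=CH2 and give the isopropenyl ether without touching the silyl ether or the hindered vinyl group.

Step 7
Reactants: 8 tert-butyl(dimethyl){[(2R)-2-methyl-2-{[(prop-1-en-2-yl)oxy]methyl}but-3-en-1-yl]oxy}silane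
Product: 9 tert-butyl(dimethyl){[(2R)-2-methyl-2-{[(1-methylcyclopropyl)oxy]methyl}but-3-en-1-yl]oxy}silane
Conditions: Et2Zn, CH2I2, CH2Cl2, 0 °C
Reagents that add atoms: diiodomethane, ICI
Why: Simmons–Smith cyclopropanation (Furukawa variant) is fastest at electron-rich alkenes, so the enol ether should be cyclopropanated in preference to the monosubstituted vinyl group on the quaternary carbon.

Step 8
Reactants: 9 tert-butyl(dimethyl){[(2R)-2-methyl-2-{[(1-methylcyclopropyl)oxy]methyl}but-3-en-1-yl]oxy}silane
Product: 10 (2S)-2-methyl-2-{[(1-methylcyclopropyl)oxy]methyl}but-3-en-1-ol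
Conditions: Bu4NF, THF, 0 → 20 °C
Reagents that add atoms: none
Why: Fluoride cleaves the Si–O bond while the cyclopropyl ether and the alkene are inert, and with no acyl or silyl group on the other arm nothing can migrate between the two oxygens.

Step 9
Reactants: 10 (2S)-2-methyl-2-{[(1-methylcyclopropyl)oxy]methyl}but-3-en-1-ol; 11 allyltrimethylsilane
Product: 12 (2S,3E)-2-methyl-2-{[(1-methylcyclopropyl)oxy]methyl}-5-(trimethylsilyl)pent-3-en-1-ol
Conditions: second-generation Hoveyda–Grubbs catalyst RuCl2(SIMes)(=CH–C6H4-2-OiPr) (5 mol %), 11 (5 equiv), CH2Cl2, 40 °C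
Reagents that add atoms: none
Why: Olefin cross-metathesis of the hindered vinyl group with the fast-reacting allylsilane used in excess should give the (E)-allylsilane with loss of ethene.

Step 10
Reactants: 12 (2S,3E)-2-methyl-2-{[(1-methylcyclopropyl)oxy]methyl}-5-(trimethylsilyl)pent-3-en-1-ol
Product: 13 (2R,3E)-2-methyl-2-{[(1-methylcyclopropyl)oxy]methyl}-5-(trimethylsilyl)pent-3-enal
Conditions: Dess–Martin periodinane, NaHCO3, CH2Cl2, 0 → 20 °C
Reagents that add atoms: none
Why: Buffered Dess–Martin oxidation of the neopentyl primary alcohol should give the non-enolisable aldehyde under non-acidic conditions that spare the allylsilane and the cyclopropyl ether.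

Step 11
Reactants: 13 (2R,3E)-2-methyl-2-{[(1-methylcyclopropyl)oxy]methyl}-5-(trimethylsilyl)pent-3-enal
Product: 16 (1R,2R,5S,8R)-8-ethenyl-1,5-dimethyl-6-oxabicyclo[3.2.1]octan-2-ol, via oxocarbenium triflate 14 (not isolated), via trimethylsilyl ether 15 (not isolated)
Conditions: Me3SiOTf (0.3 equiv), 2,6-di-tert-butyl-4-methylpyridine (0.5 equiv), CH2Cl2 (0.01 M), −78 → −30 °C; then K2CO3, MeOH, 0 °C
Reagents that add atoms: none
Why: Proposed new method: a homo-Mukaiyama aldol/Sakurai cascade in which O-silylation of the neopentyl aldehyde lets a CH2–C(O) σ-bond of the 1-methylcyclopropyl ether (a homo-enol ether with two equivalent CH2 groups) attack the C=O+ carbon, forming C2–C3 and unmasking the seven-membered oxocarbenium ion 14, which the allylsilane on C1 then captures at C5 to form C8–C5 while Me3Si+ is expelled and turns the catalyst over. The closest known reactions are the Mukaiyama aldol–Prins cascade of enol ethers (here extended by one carbon through the cyclopropane), the Lewis-acid addition of cyclopropanol derivatives to oxocarbenium ions that gives oxepanes, and allylsilane–oxocarbenium closures to 3-vinyltetrahydrofurans. Ring closures: the oxepane ring (O6–C7–C1–C2–C3–C4–C5) closes by a ring-enlarging attack through a six-centre chair (C2, C1, C7, O6, C5, C3), formally 7-endo at the new C=O+; the C8–C5 bond then closes the cyclohexane 6-exo-trig at the oxocarbenium carbon through a chair and with it the tetrahydrofuran ring (5-endo at C=O+, exo at the alkene). C2 is set in the six-centre chair with the silylated carbonyl oxygen pseudo-equatorial and the alkenyl arm of the C1 quaternary centre anti to the incoming CH2 (Felkin-type), which places OSi cis to the C1 methyl and gives (2R). C5 is fixed by the bridge, since the allylsilane on C1 can reach only one face of the ring C=O+, and C8 follows from the chair closure with the nascent vinyl group equatorial on the cyclohexane, on the side of the O6–C7 bridge (8R). The step needs the cyclopropane and not a second molecule's allylsilane to attack the aldehyde, and C–C closure from ion 14 and not from the five-membered ion that reversible ketalisation by the C2 oxygen could open; the first should be secured by the pivaldehyde-like hindrance of the aldehyde, high dilution and the intramolecular six-centre array, the second by the O–SiMe3 cap and by the fact that only 14 can close to an unstrained chair bicyclo[3.2.1] framework, the five-membered ion having to form a 7-oxanorbornane through a boat.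

Step 12
Reactants: 17 ethyl acetoacetate
Product: 18 ethyl (2E)-3-{[(trifluoromethyl)sulfonyl]oxy}but-2-enoate
Conditions: Tf2O, aq. Me4NOH, hexane, 5 → 20 °C
Reagents that add atoms: trifluoromethanesulfonic anhydride, O=S(=O)(OS(=O)(=O)C(F)(F)F)C(F)(F)F
Why: O-Triflation of the non-chelated tetramethylammonium enolate of the β-keto ester under biphasic conditions should give the (E)-enol triflate (OTf trans to the ester), which fixes the side-chain alkene geometry.

Step 13
Reactants: 18 ethyl (2E)-3-{[(trifluoromethyl)sulfonyl]oxy}but-2-enoate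
Product: 19 (2E)-4-hydroxybut-2-en-2-yl trifluoromethanesulfonate
Conditions: iBu2AlH (2.2 equiv), CH2Cl2, −78 °C
Reagents that add atoms: none
Why: Low-temperature 1,2-reduction of the enoate by the aluminium hydride should give the allylic alcohol without touching the vinyl triflate.

Step 14
Reactants: 19 (2E)-4-hydroxybut-2-en-2-yl trifluoromethanesulfonate; 20 umbelliferone (7-hydroxy-2H-chromen-2-one)
Product: 21 (2E)-4-[(2-oxo-2H-chromen-7-yl)oxy]but-2-en-2-yl trifluoromethanesulfonate
Conditions: PPh3, diisopropyl azodicarboxylate, THF, 0 → 20 °C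
Reagents that add atoms: none
Why: Mitsunobu etherification of the primary allylic alcohol with the acidic phenol (pKa about 8) takes place at the CH2 carbon, so the alkene geometry and the triflate should be preserved.

Step 15
Reactants: 16 (1R,2R,5S,8R)-8-ethenyl-1,5-dimethyl-6-oxabicyclo[3.2.1]octan-2-ol; 21 (2E)-4-[(2-oxo-2H-chromen-7-yl)oxy]but-2-en-2-yl trifluoromethanesulfonate
Product: 23 7-{[(2E)-5-[(1R,2R,5S,8R)-2-hydroxy-1,5-dimethyl-6-oxabicyclo[3.2.1]octan-8-yl]-3-methylpent-2-en-1-yl]oxy}-2H-chromen-2-one, via alkylborane 22 (not isolated)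
Conditions: 9-BBN (2.5 equiv), THF, 0 → 40 °C; then aq. Cs2CO3; then 21, Pd(dppf)Cl2 (5 mol %), AsPh3, DMF, 25 °C
Reagents that add atoms: none
Why: Anti-Markovnikov hydroboration of the vinyl group with 9-BBN (the hydroxyl being masked in the flask as its borinate) followed by B-alkyl Suzuki–Miyaura coupling with the vinyl triflate should form the C(sp3)–C(sp2) bond with retention of the (E)-geometry, since oxidative addition of zerovalent palladium to the vinyl triflate should be far faster than ionisation of the allylic aryl ether and the mild carbonate base at room temperature spares the coumarin lactone.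

**Compound list**

1 | (2E)-3-methylpent-2-en-4-yn-1-ol | C#C/C(C)=C/CO | starting material
2 | (2E)-3-methylpenta-2,4-dien-1-ol | C=C/C(C)=C/CO | intermediate
3 | [(2S,3S)-3-ethenyl-3-methyloxiran-2-yl]methanol | C=C[C@]1(C)O[C@H]1CO | intermediate
4 | tert-butyl{[(2S,3S)-3-ethenyl-3-methyloxiran-2-yl]methoxy}dimethylsilane | C=C[C@]1(C)O[C@H]1CO[Si](C)(C)C(C)(C)C | intermediate
5 | (2S)-2-({[tert-butyl(dimethyl)silyl]oxy}methyl)-2-methylbut-3-enal | C=C[C@](CO[Si](C)(C)C(C)(C)C)(C)C=O | intermediate
6 | (2R)-2-({[tert-butyl(dimethyl)silyl]oxy}methyl)-2-methylbut-3-en-1-ol | C=C[C@](CO[Si](C)(C)C(C)(C)C)(C)CO | intermediate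
7 | (2R)-2-({[tert-butyl(dimethyl)silyl]oxy}methyl)-2-methylbut-3-en-1-yl acetate | C=C[C@](CO[Si](C)(C)C(C)(C)C)(C)COC(C)=O | intermediate
8 | tert-butyl(dimethyl){[(2R)-2-methyl-2-{[(prop-1-en-2-yl)oxy]methyl}but-3-en-1-yl]oxy}silane | C=C[C@](CO[Si](C)(C)C(C)(C)C)(C)COC(C)=C | intermediate
9 | tert-butyl(dimethyl){[(2R)-2-methyl-2-{[(1-methylcyclopropyl)oxy]methyl}but-3-en-1-yl]oxy}silane | C=C[C@](CO[Si](C)(C)C(C)(C)C)(C)COC1(C)CC1 | intermediate
10 | (2S)-2-methyl-2-{[(1-methylcyclopropyl)oxy]methyl}but-3-en-1-ol | C=C[C@](CO)(C)COC1(C)CC1 | intermediate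
11 | allyltrimethylsilane | C=CC[Si](C)(C)C | starting material
12 | (2S,3E)-2-methyl-2-{[(1-methylcyclopropyl)oxy]methyl}-5-(trimethylsilyl)pent-3-en-1-ol | C[Si](C)(C)C/C=C/[C@](CO)(C)COC1(C)CC1 | intermediate
13 | (2R,3E)-2-methyl-2-{[(1-methylcyclopropyl)oxy]methyl}-5-(trimethylsilyl)pent-3-enal | C[Si](C)(C)C/C=C/[C@](C=O)(C)COC1(C)CC1 | intermediate
14 | (5R,6R)-2,6-dimethyl-5-[(trimethylsilyl)oxy]-6-[(1E)-3-(trimethylsilyl)prop-1-en-1-yl]oxepan-1-ylium (ring O=C2 oxocarbenium ion) trifluoromethanesulfonate | C[Si](C)(C)C/C=C/[C@]1(C)C[O+]=C(C)CC[C@H]1O[Si](C)(C)C.[O-]S(=O)(=O)C(F)(F)F | intermediate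
15 | {[(1R,2R,5S,8R)-8-ethenyl-1,5-dimethyl-6-oxabicyclo[3.2.1]octan-2-yl]oxy}trimethylsilane | C=C[C@@H]1[C@]2(C)CO[C@@]1(C)CC[C@H]2O[Si](C)(C)C | intermediate
16 | (1R,2R,5S,8R)-8-ethenyl-1,5-dimethyl-6-oxabicyclo[3.2.1]octan-2-ol | C=C[C@@H]1[C@]2(C)CO[C@@]1(C)CC[C@H]2O | intermediate
17 | ethyl acetoacetate | CCOC(=O)CC(C)=O | starting material
18 | ethyl (2E)-3-{[(trifluoromethyl)sulfonyl]oxy}but-2-enoate | C/C(=C\C(=O)OCC)OS(=O)(=O)C(F)(F)F | intermediate
19 | (2E)-4-hydroxybut-2-en-2-yl trifluoromethanesulfonate | C/C(=C\CO)OS(=O)(=O)C(F)(F)F | intermediate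
20 | umbelliferone (7-hydroxy-2H-chromen-2-one) | O=c1ccc2ccc(O)cc2o1 | starting material
21 | (2E)-4-[(2-oxo-2H-chromen-7-yl)oxy]but-2-en-2-yl trifluoromethanesulfonate | C/C(=C\COc1ccc2ccc(=O)oc2c1)OS(=O)(=O)C(F)(F)F | intermediate
22 | 9-{2-[(1R,2R,5S,8R)-2-(9-borabicyclo[3.3.1]nonan-9-yloxy)-1,5-dimethyl-6-oxabicyclo[3.2.1]octan-8-yl]ethyl}-9-borabicyclo[3.3.1]nonane | B1(C2CCCC1CCC2)CC[C@@H]1[C@]2(C)CO[C@@]1(C)CC[C@H]2OB1C2CCCC1CCC2 | intermediate
23 | 7-{[(2E)-5-[(1R,2R,5S,8R)-2-hydroxy-1,5-dimethyl-6-oxabicyclo[3.2.1]octan-8-yl]-3-methylpent-2-en-1-yl]oxy}-2H-chromen-2-one | C/C(=C\COc1ccc2ccc(=O)oc2c1)CC[C@@H]1[C@]2(C)CO[C@@]1(C)CC[C@H]2O | target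

**Totals**

Total step count: 15. Longest linear sequence: 12 steps (steps 1–11 and 15).

**Steps most likely to fail**

Step 11. The cyclopropane C–C bond may fail to engage the silylated aldehyde, with protonolysis of the cyclopropyl ether or intermolecular allyl transfer taking over. The ring oxocarbenium ion may be diverted through ketalisation by the C2 oxygen and reopening to the five-membered ion, and facial selectivity at C2 may be poor. The fallback uses known reactions, sets out from 6 and returns at 16. The free hydroxyl of 6 is capped with 2-methoxypropene and PPTS as the mixed ketal F1, the silyl ether is cleaved with Bu4NF to alcohol F2, and oxidation (Dess–Martin periodinane, pyridine) gives aldehyde F3, in which the two arms play the same roles as in 13. Addition of BrMgCH2CH2C(OCH2CH2O)CH3, the Grignard reagent of 2-(2-bromoethyl)-2-methyl-1,3-dioxolane and a classical ketone homoenolate equivalent, forms the C2–C3 bond and gives carbinol F4 as a mixture of carbinol epimers. Aqueous acid (1 M HCl, THF) removes both ketals, and the keto diol should close to the bicyclic ketal F5. Cross-metathesis with 11 under the conditions of step 9 gives allylsilane F6. TiCl4 at −78 °C then opens the ketal, and the allylsilane should capture the seven-membered oxocarbenium ion at C5 (intramolecular Sakurai reaction of a ketal), giving 16 together with its C2 epimer F7. F7 is oxidised (Dess–Martin periodinane) to ketone F8 and reduced with NaBH4, which should add from the axial direction and give 16; the same oxidation and reduction would recycle any C2 epimer formed in step 11 itself.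

Step 4. The tertiary allylic epoxide may ionise with conjugate capture or elimination to a dienol instead of the 1,2-shift, hydride may migrate in place of the siloxymethyl group, and enantiopurity may erode through a free cation. The fallback sets out from 1 and returns at 6, carrying the alkyne through the rearrangement so that the migration terminus is propargylic and cannot ionise in a conjugate sense. Sharpless epoxidation of 1 with the same tartrate gives epoxy alcohol F9, and silylation as in step 3 gives silyl ether F10. The MeAl(OAr)2 rearrangement gives alkynyl aldehyde F11, which is reduced in the flask with NaBH4 to alkynyl alcohol F12. Semi-hydrogenation (H2, Pd/CaCO3 poisoned with Pb(OAc)2, quinoline) then gives 6.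

Step 9. Metathesis at a vinyl group on a quaternary carbon may be slow, homodimerisation of 11 may outrun the cross reaction, and catalyst decay may bring alkene isomerisation. The fallback sets out from 9 and returns at 12, building the allylsilane by olefination instead. Ozonolysis of the vinyl group of 9 (O3, CH2Cl2/MeOH, −78 °C; then Me2S) gives aldehyde F13. Julia–Kocienski olefination with 1-phenyl-5-{[2-(trimethylsilyl)ethyl]sulfonyl}-1H-tetrazole (KN(SiMe3)2, DME, −60 °C) should give the (E)-allylsilane F14. Bu4NF buffered with AcOH at 0 °C removes the silyl ether and gives 12.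

**Further compounds**

F1 | step 11 | tert-butyl{[(2R)-2-{[(2-methoxypropan-2-yl)oxy]methyl}-2-methylbut-3-en-1-yl]oxy}dimethylsilane | C=C[C@](CO[Si](C)(C)C(C)(C)C)(C)COC(C)(C)OC
F2 | step 11 | (2S)-2-{[(2-methoxypropan-2-yl)oxy]methyl}-2-methylbut-3-en-1-ol | C=C[C@](CO)(C)COC(C)(C)OC
F3 | step 11 | (2R)-2-{[(2-methoxypropan-2-yl)oxy]methyl}-2-methylbut-3-enal | C=C[C@](C=O)(C)COC(C)(C)OC
F4 | step 11 | (4R)-4-{[(2-methoxypropan-2-yl)oxy]methyl}-4-methyl-1-(2-methyl-1,3-dioxolan-2-yl)hex-5-en-3-ol (both C3 epimers) | C=C[C@](C(O)CCC1(C)OCCO1)(C)COC(C)(C)OC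
F5 | step 11 | (4R)-4-ethenyl-1,4-dimethyl-2,8-dioxabicyclo[3.2.1]octane (both C5 epimers) | C=C[C@]1(C)COC2(C)CCC1O2
F6 | step 11 | (4R)-1,4-dimethyl-4-[(1E)-3-(trimethylsilyl)prop-1-en-1-yl]-2,8-dioxabicyclo[3.2.1]octane (both C5 epimers) | C[Si](C)(C)C/C=C/[C@]1(C)COC2(C)CCC1O2
F7 | step 11 | (1R,2S,5S,8R)-8-ethenyl-1,5-dimethyl-6-oxabicyclo[3.2.1]octan-2-ol | C=C[C@@H]1[C@]2(C)CO[C@@]1(C)CC[C@@H]2O
F8 | step 11 | (1R,5S,8R)-8-ethenyl-1,5-dimethyl-6-oxabicyclo[3.2.1]octan-2-one | C=C[C@@H]1[C@]2(C)CO[C@@]1(C)CCC2=O
F9 | step 4 | [(2S,3S)-3-ethynyl-3-methyloxiran-2-yl]methanol | C#C[C@]1(C)O[C@H]1CO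
F10 | step 4 | tert-butyl{[(2S,3S)-3-ethynyl-3-methyloxiran-2-yl]methoxy}dimethylsilane | C#C[C@]1(C)O[C@H]1CO[Si](C)(C)C(C)(C)C
F11 | step 4 | (2S)-2-({[tert-butyl(dimethyl)silyl]oxy}methyl)-2-methylbut-3-ynal | C#C[C@](CO[Si](C)(C)C(C)(C)C)(C)C=O
F12 | step 4 | (2R)-2-({[tert-butyl(dimethyl)silyl]oxy}methyl)-2-methylbut-3-yn-1-ol | C#C[C@](CO[Si](C)(C)C(C)(C)C)(C)CO
F13 | step 9 | (2R)-2-({[tert-butyl(dimethyl)silyl]oxy}methyl)-2-methyl-3-[(1-methylcyclopropyl)oxy]propanal | O=C[C@](CO[Si](C)(C)C(C)(C)C)(C)COC1(C)CC1
F14 | step 9 | tert-butyl(dimethyl){[(2R,3E)-2-methyl-2-{[(1-methylcyclopropyl)oxy]methyl}-5-(trimethylsilyl)pent-3-en-1-yl]oxy}silane | C[Si](C)(C)C/C=C/[C@](CO[Si](C)(C)C(C)(C)C)(C)COC1(C)CC1
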